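81.8% is the plateau share (a selectivity), target over target plus side product at the last readings of cedar, birch and ash pooled. Taken singly, birch gives 81.2% and cedar 82.6%, with ash at 81.8% between them.

| flask | starting material | coupling partner | remark | time |
|---|---|---|---|---|
| cedar | 15 mM | 14.2 mM | run made earlier |  |
| birch | 7.5 mM | 14.2 mM | run made earlier |  |
| ash | 30 mM | 14.2 mM | run made earlier |  |
| green | 15 mM | 14.2 mM | a closed flask charged with all of it at once and left for 4.0 h | 4.0 h |
| violet | 15 mM | 14.2 mM (fed, over 3.20 h) | a stirred flask in which coupling partner is dosed at a steady rate over 3.20 h without added volume, worked up at 4.0 h | 4.0 h |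
| red | 15 mM (fed, over 3.20 h) | 14.2 mM | a stirred flask in which starting material is dosed at a steady rate over 3.20 h without added volume, worked up at 4.0 h | 4.0 h |
| ochre | 15 mM | 14.2 mM | one stirred flow tank at steady state, fed with the mixture as stated, mean residence time 4.0 h |  |

| run | time / h | target / % | side product / % |
|---|---|---|---|
| cedar | 0.667 | 8.3 | 1.0 |
| cedar | 1.33 | 16.6 | 2.6 |
| cedar | 2.00 | 20.4 | 2.9 |
| cedar | 2.50 | 21.3 | 4.3 |
| cedar | 3.00 | 22.0 | 3.9 |
| cedar | 4.00 | 21.3 | 4.5 |
| birch | 0.333 | 3.1 | 0.5 |
| birch | 0.500 | 7.3 | 0.7 |
| birch | 0.833 | 11.1 | 1.5 |
| birch | 1.33 | 17.0 | 2.6 |
| birch | 2.50 | 21.3 | 4.2 |
| birch | 4.00 | 21.1 | 4.9 |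
| ash | 0.667 | 8.5 | 0.9 |
| ash | 1.33 | 16.7 | 2.5 |
| ash | 2.00 | 20.7 | 3.7 |
| ash | 2.50 | 21.8 | 4.8 |
| ash | 3.00 | 21.0 | 4.1 |
| ash | 4.00 | 22.0 | 4.9 |

(readings scatter by 0.5 percentage points)

- the stated concentrations are those of everything mixed, before any reaction; amounts are the same in each set-up
- the earlier runs were read with a standard deviation of 0.5 percentage points
- the feed brings no volume worth counting
- the earlier runs were made in a closed, stirred flask

- the set-up with the highest share of target in all that became target or side product, at the outlet or at the end ("none" if the first two lie within 2 percentage points) (green / violet / red / ochre / none)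
- share of target in all that became target or side product, at the outlet or at the end, green
- share of target in all that became target or side product, at the outlet or at the end, violet
- share of target in all that became target or side product, at the outlet or at the end, red
- share of target in all that became target or side product, at the outlet or at the end, ochre

The ladder starts at the turnover time, the last target reading of cedar over its early slope, 1.71 h, shorter than the other times in play. On this rung cedar fills: at 2.00 h its target stands at 95.8% of the last reading, and target plus side product end near a quarter of the charge. Next comes the dosing time 3.20 h, or 1.87 turnover times, then the 4.0 h of the run, or 2.34. Red therefore has 0.468 turnover times after its feed ends, fewer than one, and is read young. Young cedar shows a higher share, 86.5% at 1.33 h, so red should sit a little above the plateau share.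

If each product took one coupling partner, ash would use 56.8% of the partner charge and birch 13.7%. Yet their shares differ by 0.60 percentage points, less than the 1.5 points by which one standard deviation on the last side-product reading of ash moves the ash share. So this reckoning lets each portion of starting material split alike, whenever it enters and whatever partner stands beside it: green, violet and ochre near 81.8%, red slightly higher, and none best.

The forecast differs. It names green best, with 82% for green, 72% for violet, 79% for red and 70% for ochre, and its ground for the last two figures is: “Violet and ochre keep the partner low throughout”.

The flasks give 82.7% for green, 82.7% for violet, 83.7% for red and 83.4% for ochre. They lie 1 point apart, less than 2 points, so the answer is none.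

    starting material → intermediate B (k = 0.00711 /min)
    intermediate A → decomposed reagent (k = 0.0214 /min)
    intermediate B → target (k = 0.0376 /min)
    starting material → intermediate A (k = 0.0254 /min)
    coupling partner ⇌ dormant form (K = 0.455, k = 0.0476 /min)
    intermediate A → side product (k = 0.00135 /min)

In green, half of the turnover up to 4.00 h of the loss of coupling partner to dormant form is done by 0.0760 h, earlier than the 0.356 h of the making of intermediate A from starting material, and at 4.00 h coupling partner stands at 68.7% of its own charge beside 4.44 mM of dormant form. Beside the plateau share of 81.8% read from the runs, one more flask, like green but with 35 mM of coupling partner, gives 82.7%.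

The readings are calculated from invented constants, noise included.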